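# Radermachol by naphthalyne insertion into an acylindanedione: synthesis proposal

**Compound numbers used throughout**

1 2-bromo-1,4-dimethoxynaphthalene · 2 its 2-lithio derivative · 3 the derived dimethyl boronate · 4 1,4-dimethoxynaphthalen-2-ol · 5 3-bromo-1,4-dimethoxynaphthalen-2-ol · 6 its trimethylsilyl ether · 7 the 3-lithio silyl ether · 8 the lithium 3-silylnaphthoxide · 9 the silyl triflate (aryne precursor) · 10 indane-1,3-dione · 11 3-methylbut-2-enoic acid · 12 the enol ester of 10 and 11 · 13 2-(3-methylbut-2-enoyl)indane-1,3-dione · 14 1,4-dimethoxy-2,3-naphthalyne · 15 the C-arylated aryl anion · 16 the benzocyclobutenoxide · 17 the ring-expanded triketone · 18 the naphthalene-1,4-diol · 19 radermachol.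

Remark on the chemistry: the form with a ring D ketone and a ring B enol (the target as drawn) and the form with a ring D naphthol and a ring B ketone are tautomers that exchange one proton inside a six-membered hydrogen-bonded chelate. The last product is therefore written in the form of the target. Compounds 13 and 17 are drawn as keto forms although they are largely enolised.

## Analysis of the target

Radermachol (19, C24H16O4) is a flat pentacycle. A furan (ring C: O1, C2, C3, C4, C5) carries the 2-methylprop-1-enyl group on C2. Through C4–C5 it is fused to a six-membered carbocycle (ring D) that holds a ketone and a benzo ring (ring E). Through C3–C4 and the neighbouring ring D carbon (the central carbon) it is fused to a seven-membered ring B. Ring B is completed by a ketone carbon on furan C3, the o-phenylene of benzo ring A and an enol carbon (C–OH) on the central carbon.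

The molecule has no stereocentre and the side-chain alkene has no E/Z isomers, so no stereochemical relationship has to be set. The sensitive parts are the electron-rich alkenylfuran (acids, electrophiles, oxidants) and the vinylogous acid formed by the enol OH and the ring D ketone.

The difficulty is ring B: a seven-membered ring made only of sp2 carbons, peri-fused across three contiguous fully substituted carbons (furan C3, furan C4, central carbon). Four oxygens must also land on the right carbons. A direct seven-membered closure onto the hindered furan C3 or onto the central carbon is unattractive.

The route rests on one feature. Seen from ring A, ring B is a phthaloyl unit: the ketone carbon and the enol carbon are in a 1,5-relationship through ring A. Its remaining edge, furan C4 and the central carbon, is a pair of adjacent carbons of ring D. Ring D, with O1 on C5 and the ketone para to it, is a 1,4-dioxygenated naphthalene in tautomeric disguise. The phthaloyl unit plus furan C3 is indane-1,3-dione (10), and the C4–central carbon edge is the triple bond of a 2,3-naphthalyne (14).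

## Retrosynthetic reasoning

**19 to 17.** The furan O1–C2 bond is cut first. C2 then becomes a ketone carbon and O1 a naphthol oxygen, and ring D is written in its naphthalene-1,4-diol form 18. Both ring D oxygens are masked as methyl ethers in 17. The cut is made here because it turns the heterocycle into an o-hydroxyaryl 1,3-diketone, which closes to a furan by simple acid-mediated dehydration. It also puts the acid-labile alkenylfuran at the very end. The forward reaction must cleave two aryl methyl ethers and close the furan onto the enoyl ketone. Closure onto the ring ketone would need a bridgehead double bond in a bridged bicycle, so only one furan can form.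

**17 to 13 and 14.** In 17 the two bonds from ring D into ring B are cut together: furan C3 to C4, and central carbon to enol carbon. This is the reverse of an aryne insertion into a C–C(=O) bond. It returns the symmetrical naphthalyne 14 and the triketone 13, in which ring B is contracted to the five-membered ring of an indanedione. The cut is chosen over any single-bond ring B closure because the seven-membered ring then arises by two-carbon ring expansion. All 26 carbons of 17 come from two symmetrical partners, so no regiochemical question exists. The forward reaction must add the triketone carbon to 14 and then have the aryl anion attack a ring carbonyl, not the enoyl carbonyl.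

**14 to 1.** The aryne 14 is released by fluoride from the o-silylaryl triflate 9. Compound 9 comes from naphthoxide 8, formed by 1,3-migration of silicon from oxygen to carbon in the lithio silyl ether 7. Compound 7 comes from silyl ether 6 of bromonaphthol 5. The bromine of 5 is placed by electrophilic substitution of naphthol 4 at its only free position on the oxygenated ring. The hydroxyl of 4 comes from bromide 1 by lithiation, borylation and oxidation. Each of these steps is standard for this precursor class.

**13 to 10 and 11.** The exocyclic C–C(=O) bond of 13 is cut to give indane-1,3-dione (10) and 3-methylbut-2-enoic acid (11). The forward step is a carbodiimide-mediated O-acylation to enol ester 12, followed by acyl shift to carbon. This is preferred to building the dione ring by ester condensation with an enolisable enone, which would self-condense.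

## Alternatives that were turned down

**Alternative 1:** The bond between the central carbon and furan C4 is cut (ring D), and afterwards the bond between the ring B ketone carbon and furan C3.
- Forward key step: the open 1,3-diketone A2 is a 2-aryl-5-(2-methylprop-1-enyl)furan whose aryl ring carries the diketone. Mn(OAc)3 with Cu(OAc)2 in acetic acid oxidises it to the α-radical. This radical closes a six-membered ring on the furan β-carbon next to the aryl group, and oxidation with proton loss restores the heteroarene. The product is keto acid A1, from which ring B would be closed by Friedel–Crafts acylation at furan C3.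
- For it: ring D and its para-dioxygenation appear with no protecting groups on the ring D oxygens and no ether cleavage at the end. On that point it is stronger than the chosen route. Electrophilic diketone radicals add readily to electron-rich heteroarenes, and the six-membered closure is geometrically easy.
- Against it: trivalent manganese and divalent copper in hot acetic acid meet the most oxidisable part of the molecule, the alkenylfuran. A2 is a linear precursor that needs a cross-coupling and a Claisen condensation, roughly six or seven steps, and its o-carboxy diketone tends to lactonise. The seven-membered ring is left to a late, acid-promoted acylation at a hindered furan β-carbon beside the acid-sensitive side chain.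
- Comparison: the chosen strategy makes ring B in the same step that joins the fragments, and keeps the side chain as a robust enone until the last step.

**Alternative 2:** The furan O1–C2 bond and both bonds to the ring B ketone carbon are cut, with CO as the one-carbon unit.
- Forward key step: bromo ketone A4 is a 1-naphthol carrying the enyne at C2, a 2-bromobenzoyl group at C3 and a methoxy group at C4. Under CO with Pd(PPh3)4 and K2CO3 it would undergo oxidative addition, CO insertion, anti-attack of the naphthoxide on the palladium-bound alkyne and reductive elimination. The product is radermachol O-methyl ether A3, to be demethylated.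
- For it: two rings and three bonds form in one catalytic operation. The alkyne fixes which carbon becomes furan C2, so the question of which carbonyl closes the furan never arises. On bond count per step and on this regiochemical point it is the stronger plan. The intermolecular carbonylative annulation of o-alkynylphenols with aryl halides is established.
- Against it: A4 is a naphthalene with four different contiguous substituents and two differentiated ring D oxygens, reached only after a long sequence that includes coupling of a volatile enyne. The free o-alkynylnaphthol can cycloisomerise to the 3-unsubstituted furan without taking up CO. The tethered acylpalladium must reach the alkyne through a medium-sized palladacycle. Carbopalladation without CO would give a six-membered ring. An ether cleavage beside the alkenylfuran is still needed.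
- Comparison: the chosen route gives up this elegance for two symmetrical fragments made in one and four steps, and a total of seven steps.

**Alternative 3:** The bond between furan C5 and ring E is cut.
- Forward key step: bromo ketone A6 is the tricyclic furan-fused benzotropone methyl enol ether with a 2-bromobenzoyl group on the central carbon and a free C5–H. With Pd(OAc)2, PCy3, K2CO3 and pivalic acid it would undergo oxidative addition, concerted metalation–deprotonation at furan C5 and reductive elimination. The product is radermachol methyl enol ether A5, whose vinylogous ester is hydrolysed at the end.
- For it: direct arylation of a furan α-C–H bond in a six-membered closure is among the most dependable C–H functionalisations. The final unmasking is milder than a BBr3 demethylation. On both points it is stronger than the chosen route.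
- Against it: the real problem is only moved into A6, a seven-membered ring fused at the 3,4-bond of a furan that also carries the alkenyl group and a free α-position. This is the most acid- and oxidant-labile version of the heterocycle and has no simple assembly. Attaching the 2-bromobenzoyl group to the central carbon competes with O-acylation. Hot carbonate with divalent palladium invites Heck-type reactions of the side-chain alkene.
- Comparison: the chosen route builds ring B first, by ring expansion, and leaves the easiest ring, the furan, for the end.

Key step: step 6

## Route

Step 1
Reactants: 1 2-bromo-1,4-dimethoxynaphthalene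
Product: 4 1,4-dimethoxynaphthalen-2-ol, via 1,4-dimethoxy-2-naphthyllithium 2 (not isolated), via dimethyl 1,4-dimethoxy-2-naphthylboronate 3 (not isolated)
Conditions: n-BuLi, THF, −78 °C; B(OMe)3, −78 °C → rt; 30% H2O2, AcOH, 0 °C → rt
Reagents that add atoms: hydrogen peroxide, OO (the hydroxyl oxygen of 4); n-butyllithium, [Li]CCCC, and trimethyl borate, COB(OC)OC, leave lithium and boron only in 2 and 3
Why: Bromine–lithium exchange, borylation and oxidation of the aryl boronate (1,2-shift of the aryl group from boron to oxygen) is the standard way from an aryl bromide to a phenol; the acidic oxidation medium keeps the electron-rich naphthol protonated and away from air oxidation.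

Step 2
Reactants: 4 1,4-dimethoxynaphthalen-2-ol
Product: 5 3-bromo-1,4-dimethoxynaphthalen-2-ol
Conditions: NBS (1.0 equiv), i-Pr2NH (0.1 equiv), CH2Cl2, −78 → 0 °C, dark
Reagents that add atoms: N-bromosuccinimide, O=C1CCC(=O)N1Br
Why: Electrophilic aromatic bromination, amine-catalysed for ortho delivery; C3 is the only free position of the oxygenated ring and lies ortho to both the hydroxyl and a methoxy group, and dry, cold conditions disfavour oxidative demethylation.

Step 3
Reactants: 5 3-bromo-1,4-dimethoxynaphthalen-2-ol
Product: 6 (3-bromo-1,4-dimethoxynaphthalen-2-yl)oxy-trimethylsilane
Conditions: (Me3Si)2NH, THF, 70 °C; volatiles removed in vacuo, crude used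
Reagents that add atoms: hexamethyldisilazane, C[Si](C)(C)N[Si](C)(C)C
Why: O-silylation of a phenol with hexamethyldisilazane gives only ammonia beside the silyl ether, so the moisture-sensitive product can be carried on without purification.

Step 4
Reactants: 6 (3-bromo-1,4-dimethoxynaphthalen-2-yl)oxy-trimethylsilane
Product: 9 1,4-dimethoxy-3-(trimethylsilyl)naphthalen-2-yl trifluoromethanesulfonate, via the 3-lithio silyl ether 7 (not isolated), via lithium 1,4-dimethoxy-3-(trimethylsilyl)naphthalen-2-olate 8 (not isolated)
Conditions: n-BuLi, THF, −100 → −78 °C; Tf2O, −78 → 0 °C
Reagents that add atoms: trifluoromethanesulfonic anhydride, O=S(=O)(OS(=O)(=O)C(F)(F)F)C(F)(F)F; n-butyllithium, [Li]CCCC, leaves lithium only in 7 and 8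
Why: Bromine–lithium exchange is followed by a fast 1,3-shift of silicon from oxygen to carbon (retro-Brook rearrangement), driven by the change from a C–Li to an O–Li bond; the naphthoxide is then triflated, the usual end of an o-silylaryl triflate synthesis.

Step 5
Reactants: 10 indane-1,3-dione; 11 3-methylbut-2-enoic acid
Product: 13 2-(3-methylbut-2-enoyl)indane-1,3-dione, via 3-oxoinden-1-yl 3-methylbut-2-enoate 12 (not isolated)
Conditions: DCC (1.1 equiv), DMAP (1.2 equiv), CH2Cl2, 0 °C → rt; dilute HCl wash
Reagents that add atoms: none
Why: Steglich-type activation gives the enol ester 12, and DMAP then carries the acyl group from oxygen to carbon through an acylpyridinium/dionate ion pair (C-acylation of cyclic 1,3-diones with carboxylic acids, DCC and DMAP); the shift is pulled forward because the strongly acidic triketone is removed as its DMAP salt.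

Step 6
Reactants: 13 2-(3-methylbut-2-enoyl)indane-1,3-dione; 9 1,4-dimethoxy-3-(trimethylsilyl)naphthalen-2-yl trifluoromethanesulfonate
Product: 17 ring-expanded triketone (racemic; seven-membered ring made of the CH that bears the 3-methylbut-2-enoyl group, a ketone, the o-phenylene of ring A, a second ketone and C2–C3 of 1,4-dimethoxynaphthalene), via 1,4-dimethoxy-2,3-naphthalyne 14 (not isolated), via the C-arylated aryl anion 15 (not isolated), via the benzocyclobutenoxide 16 (not isolated)
Conditions: CsF (4 equiv), MeCN, 80 °C, 9 (1.5 equiv) added over 1 h; aq. NaH2PO4 work-up
Reagents that add atoms: none
Why: Fluoride attacks the silicon of 9 and expels triflate to give the symmetrical naphthalyne 14, while CsF also converts 13 into its cesium enolate. The enolate carbon adds to 14 to give aryl anion 15, which closes 4-exo-trig on one of the two equivalent indanedione carbonyls to give 16; retro-aldol opening of 16 breaks the old ring C–C(=O) bond and releases the stabilised β-diketone enolate of 17, protonated on work-up. The closest known reaction type is the aryne acyl-alkylation of β-dicarbonyl compounds, the σ-insertion of an aryne into a C–C(=O) bond, which expands cyclic β-keto esters and 1,3-diketones by two carbons; the donor here is such a cyclic 1,3-diketone with an additional α-acyl group. Ring B is therefore not closed by a seven-membered cyclisation: the only closure is the 4-exo-trig step, and the seven-membered ring results from fragmentation of the strained fused four- and five-membered bicycle. The one new sp3 carbon, the CH between the two ketones, forms racemic under no control, epimerises through its enol and becomes the sp2 furan C3 in step 7. No regiochemistry arises, because both aryne carbons and both ring carbonyls are equivalent. Two selectivities are needed: C- over O-arylation, which the soft in-plane aryne LUMO and the loosely bound cesium counter-ion in MeCN should favour, and attack of 15 on a ring carbonyl and not on the enoyl carbonyl, which is favoured statistically and by the higher electrophilicity of the strained aryl ketones over the conjugated enone carbonyl. Slow addition of 9 keeps 14 dilute against the enolate and limits aryne oligomerisation and a second arylation of the product enolate.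

Step 7
Reactants: 17 ring-expanded triketone
Product: 19 radermachol, via the naphthalene-1,4-diol 18 (not isolated)
Conditions: BBr3 (5 equiv), CH2Cl2, −78 → 0 °C; H2O, 0 °C → rt, under argon
Reagents that add atoms: none
Why: BBr3 cleaves aryl methyl ethers by coordination to oxygen and bromide attack at methyl, and both methoxy groups sit beside carbonyl-bearing substituents that chelate boron, so both should go at or below 0 °C. The freed hydroxyl next to the side chain adds 5-exo-trig to the enoyl ketone and loses water to give the aromatic furan (acid-mediated cyclodehydration of an o-hydroxyaryl 1,3-diketone to a 3-acylbenzofuran); closure on the ring ketone would need a bridgehead double bond and cannot aromatise, so it is unproductive. The second hydroxyl stays in the hydrogen-bonded chelate with the ring B carbonyl, which is the vinylogous acid of the target.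

## Compound list

1 | 2-bromo-1,4-dimethoxynaphthalene | COc1cc(Br)c(OC)c2ccccc12 | starting material
2 | (1,4-dimethoxynaphthalen-2-yl)lithium | COc1cc([Li])c(OC)c2ccccc12 | intermediate
3 | dimethyl (1,4-dimethoxynaphthalen-2-yl)boronate | COB(OC)c1cc(OC)c2ccccc2c1OC | intermediate
4 | 1,4-dimethoxynaphthalen-2-ol | COc1cc(O)c(OC)c2ccccc12 | intermediate
5 | 3-bromo-1,4-dimethoxynaphthalen-2-ol | COc1c(Br)c(O)c(OC)c2ccccc12 | intermediate
6 | (3-bromo-1,4-dimethoxynaphthalen-2-yl)oxy-trimethylsilane | COc1c(Br)c(O[Si](C)(C)C)c(OC)c2ccccc12 | intermediate
7 | [1,4-dimethoxy-3-(trimethylsilyloxy)naphthalen-2-yl]lithium | COc1c([Li])c(O[Si](C)(C)C)c(OC)c2ccccc12 | intermediate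
8 | lithium 1,4-dimethoxy-3-(trimethylsilyl)naphthalen-2-olate | COc1c([Si](C)(C)C)c(O[Li])c(OC)c2ccccc12 | intermediate
9 | 1,4-dimethoxy-3-(trimethylsilyl)naphthalen-2-yl trifluoromethanesulfonate | COc1c([Si](C)(C)C)c(OS(=O)(=O)C(F)(F)F)c(OC)c2ccccc12 | intermediate
10 | indane-1,3-dione | O=C1CC(=O)c2ccccc12 | starting material
11 | 3-methylbut-2-enoic acid | CC(C)=CC(=O)O | starting material
12 | 3-oxoinden-1-yl 3-methylbut-2-enoate | CC(C)=CC(=O)OC1=CC(=O)c2ccccc12 | intermediate
13 | 2-(3-methylbut-2-enoyl)indane-1,3-dione | CC(C)=CC(=O)C1C(=O)c2ccccc2C1=O | intermediate
14 | 1,4-dimethoxy-2,3-naphthalyne (2,3-didehydro-1,4-dimethoxynaphthalene) | COC1=C2C=CC=CC2=C(OC)C#C1 | intermediate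
15 | aryl anion from C-arylation: cesium salt of 2-(1,4-dimethoxynaphthalen-2-yl)-2-(3-methylbut-2-enoyl)indane-1,3-dione carbanion at naphthalene C3 | CC(C)=CC(=O)C1(c2[c-]c(OC)c3ccccc3c2OC)C(=O)c2ccccc2C1=O.[Cs+] | intermediate
16 | cesium benzocyclobutenoxide (four-membered ring fused to the naphthalene and to the indanone ring; racemic) | CC(C)=CC(=O)C12C(=O)c3ccccc3C1([O-])c1c2c(OC)c2ccccc2c1OC.[Cs+] | intermediate
17 | ring-expanded triketone: dimethoxynaphtho-fused benzocycloheptenedione with the 3-methylbut-2-enoyl group on the sp3 ring carbon (racemic, enolisable) | CC(C)=CC(=O)C1C(=O)c2ccccc2C(=O)c2c1c(OC)c1ccccc1c2OC | intermediate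
18 | naphthalene-1,4-diol corresponding to 17 (racemic, enolisable) | CC(C)=CC(=O)C1C(=O)c2ccccc2C(=O)c2c1c(O)c1ccccc1c2O | intermediate
19 | radermachol | CC(C)=Cc1oc2c3c(c(O)c4ccccc4c(=O)c13)C(=O)c1ccccc1-2 | target

## Step count and weak points

Total: 7 steps. Longest linear sequence: 6 steps (steps 1, 2, 3, 4, 6, 7); step 5 is a one-step side branch.

**Step 6 (key step).**
- What may go wrong: the most likely failure is O-arylation of the triketone anion. Its charge sits largely on oxygen, and its carbon must become quaternary beside an ortho-methoxy group. The second danger is attack of the aryl anion on the enoyl carbonyl, which would shift the acyl group onto the naphthalene without ring expansion, or conjugate addition to the enone. Simple protonation of the aryl anion would stop the sequence at arylation.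
- Fallback: from 10 and 9 back to 17, with the acyl group introduced after the ring expansion. Indane-1,3-dione (10) and 9 with CsF in MeCN should give the ring-expanded diketone F1 by the same insertion. The donor is now a plain cyclic 1,3-diketone with a secondary, unhindered carbon and only two equivalent carbonyl groups. The benzylic ketone of F1 is then converted into its lithium enolate with LiN(SiMe3)2 (2.2 equiv, toluene–THF, 0 °C) and C-acylated with 3-methylbut-2-enoyl chloride to give 17.

**Step 7.**
- What may go wrong: HBr may add across the side-chain alkene, or bromide may add in conjugate fashion to the enone. The enol oxygen may close on the enone under acid to a dihydropyranone. The second ether may cleave incompletely. The diol may be oxidised by air before it cyclises.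
- Fallback: from 17 back to 19, replacing Lewis-acid ether cleavage by oxidative dealkylation and reduction. (NH4)2Ce(NO3)6 in MeCN–H2O at 0 °C should convert the dimethoxynaphthalene into the naphthoquinone F2. Na2S2O4 in EtOAc–H2O reduces F2 to the diol 18. A trace of p-TsOH in toluene at rt under argon closes 18 to 19.

**Step 2.**
- What may go wrong: the very electron-rich naphthol may be oxidised by the brominating agent (oxidative demethylation towards quinones) in place of substitution at C3.
- Fallback: from 4 back to 9 without electrophilic halogenation; it also bypasses steps 3 and 4. Naphthol 4 and isopropyl isocyanate (cat. Et3N, CH2Cl2) give the N-isopropylcarbamate F3. After transient N-silylation (TMSOTf, TMEDA), directed ortho-lithiation with n-BuLi occurs at C3, between the carbamate and a methoxy group, and Me3SiCl gives the silyl carbamate F4. DBU and Et2NH in MeCN at 40 °C release the silyl naphthol F5 as its amidinium salt, and PhNTf2 in the same flask converts it into 9.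

**Step 5.**
- What may go wrong: Michael addition of the dione to the activated acid, self-condensation of 10, stalling at the O-acyl stage, or deconjugation of the acyl group through a vinylketene.
- Fallback: from 10 back to 13, building the alkene by aldol addition and dehydration. Compound 10 with Ac2O, Et3N and DMAP gives 2-acetylindane-1,3-dione F6. Its dianion (LiN(i-Pr)2, 2.2 equiv, THF, −78 °C) adds to acetone to give the tertiary aldol F7. Dehydration with cat. p-TsOH in toluene at 60 °C gives 13.

Further compounds

F1 | step 6 | ring-expanded diketone without the acyl group: 7-ring of CH2, ketone, o-phenylene, ketone and C2–C3 of 1,4-dimethoxynaphthalene | O=C1Cc2c(OC)c3ccccc3c(OC)c2C(=O)c2ccccc12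
F2 | step 7 | naphthoquinone corresponding to 17 (racemic, enolisable) | CC(C)=CC(=O)C1C(=O)c2ccccc2C(=O)C2=C1C(=O)c1ccccc1C2=O
F3 | step 2 | 1,4-dimethoxynaphthalen-2-yl N-(propan-2-yl)carbamate | COc1cc(OC(=O)NC(C)C)c(OC)c2ccccc12
F4 | step 2 | 1,4-dimethoxy-3-(trimethylsilyl)naphthalen-2-yl N-(propan-2-yl)carbamate | COc1c([Si](C)(C)C)c(OC(=O)NC(C)C)c(OC)c2ccccc12
F5 | step 2 | 1,4-dimethoxy-3-(trimethylsilyl)naphthalen-2-ol | COc1c([Si](C)(C)C)c(O)c(OC)c2ccccc12
F6 | step 5 | 2-acetylindane-1,3-dione | CC(=O)C1C(=O)c2ccccc2C1=O
F7 | step 5 | 2-(3-hydroxy-3-methylbutanoyl)indane-1,3-dione | CC(C)(O)CC(=O)C1C(=O)c2ccccc2C1=O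
A1 | alternative 1 | 2-[5-hydroxy-2-(2-methylprop-1-enyl)naphtho[1,2-b]furan-4-carbonyl]benzoic acid | CC(C)=Cc1cc2c(o1)c1ccccc1c(O)c2C(=O)c1ccccc1C(=O)O
A2 | alternative 1 | 2-[3-[2-[5-(2-methylprop-1-enyl)furan-2-yl]phenyl]-3-oxopropanoyl]benzoic acid | CC(C)=Cc1ccc(o1)-c1ccccc1C(=O)CC(=O)c1ccccc1C(=O)O
A3 | alternative 2 | radermachol O-methyl ether (methyl on the ring D oxygen) | CC(C)=Cc1oc2c3ccccc3c(OC)c3c2c1C(=O)c1ccccc1C3=O
A4 | alternative 2 | (2-bromophenyl)[4-hydroxy-1-methoxy-3-(4-methylpent-3-en-1-ynyl)naphthalen-2-yl]methanone | CC(C)=CC#Cc1c(O)c2ccccc2c(OC)c1C(=O)c1ccccc1Br
A5 | alternative 3 | radermachol methyl enol ether | CC(C)=Cc1oc2c3c1C(=O)c1ccccc1C(OC)=C3C(=O)c1ccccc1-2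
A6 | alternative 3 | furan-fused benzotropone methyl enol ether with a 2-bromobenzoyl group on the central carbon and a free furan C5–H | CC(C)=Cc1occ2c1C(=O)c1ccccc1C(OC)=C2C(=O)c1ccccc1Br
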